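## Retrosynthetic overview

1. Cyclohexene core: ring expansion of a 1,2-dimethyl-1,2-bis(styryl)cyclobutane with Ni(0) and a chiral NHC. The quaternary–quaternary ring bond is broken and re-made to the benzylic CH, which sets both stereocentres.
2. Cyclobutane: head-to-head [2+2] photodimer of 5,7-dimethoxy-8-[(E)-3-methylbuta-1,3-dienyl]coumarin across its isopropenyl C=C.
3. Diene: Heck coupling of 8-iodo-5,7-dimethoxycoumarin with isoprene.
4. Iodocoumarin: C8 iodination of 5,7-dimethoxycoumarin, made from 3,5-dimethoxyphenol and ethyl propiolate; the phenol comes from resorcinol by O-methylation and meta C–H borylation/oxidation.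
5. Ring order: benzene ring (bought) → pyranone → cyclobutane → cyclohexene (by expansion of the cyclobutane).

Assumption: a one-pot, two-stage operation whose intermediate is not isolated is counted as one step. The target SMILES corresponds to (1R,6R), with the coumarinyl on C1 and the styryl on C6 cis.

## Route

Step 1
Reactants: 1 resorcinol (benzene-1,3-diol)
Product: 2 1,3-dimethoxybenzene
Conditions: MeI (2.5 equiv), K2CO3 (2.5 equiv), acetone, reflux
Reagents that add atoms: iodomethane, CI
Why: Williamson ether synthesis, in which both phenoxide oxygens are methylated by SN2 on MeI; no stereocentre is involved.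

Step 2
Reactants: 2 1,3-dimethoxybenzene
Product: 4 3,5-dimethoxyphenol, via 3,5-dimethoxyphenyl pinacol boronate 3 (not isolated)
Conditions: [Ir(OMe)(cod)]2 (1 mol %), dtbpy (2 mol %), B2pin2 (0.55 equiv), THF, 80 °C; then aq. Oxone, acetone, rt
Reagents that add atoms: Oxone (potassium peroxymonosulfate), [K+].[O-]S(=O)(=O)OO; bis(pinacolato)diboron, CC1(C)OB(OC1(C)C)B1OC(C)(C)C(C)(C)O1 (its boryl group stays only in intermediate 3)
Why: Sterically controlled Ir-catalysed C–H borylation takes the only C–H with no ortho substituent (C5), and ipso oxidation of the C–B bond by peroxymonosulfate gives the phenol (one-pot C–H borylation/oxidation).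

Step 3
Reactants: 4 3,5-dimethoxyphenol; 5 ethyl propiolate
Product: 6 5,7-dimethoxy-2H-chromen-2-one (5,7-dimethoxycoumarin)
Conditions: Pd2(dba)3·CHCl3 (2.5 mol %), NaOAc (cat.), HCO2H, rt
Reagents that add atoms: none
Why: Pd-catalysed ortho-hydroarylation of the alkynoate followed by lactonisation (Pechmann-type coumarin synthesis); the two ortho positions of 4 are equivalent, so only the 5,7-dimethoxy isomer can form.

Step 4
Reactants: 6 5,7-dimethoxy-2H-chromen-2-one
Product: 7 8-iodo-5,7-dimethoxy-2H-chromen-2-one
Conditions: NIS (1.05 equiv), TFA (10 mol %), MeCN, 0 °C → rt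
Reagents that add atoms: N-iodosuccinimide, O=C1CCC(=O)N1I
Why: Electrophilic aromatic iodination at C8, which is ortho to O1 and 7-OMe and para to 5-OMe; C6 is flanked by two methoxy groups and the pyranone C3 is far less nucleophilic.

Step 5
Reactants: 7 8-iodo-5,7-dimethoxy-2H-chromen-2-one; 8 isoprene (2-methylbuta-1,3-diene, 6 equiv)
Product: 9 5,7-dimethoxy-8-[(1E)-3-methylbuta-1,3-dien-1-yl]-2H-chromen-2-one
Conditions: Pd(OAc)2 (5 mol %), Bu4NCl (1 equiv), NaHCO3 (2.5 equiv), BHT (cat.), DMF, 60 °C, sealed tube; product stored cold and used at once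
Reagents that add atoms: none
Why: Mizoroki–Heck arylation of a 1,3-diene under Jeffery conditions: aryl-Pd adds to the unhindered CH2 of the monosubstituted vinyl end, and β-hydride elimination of the benzylic H from the π-allyl gives the conjugated (E)-1-aryl diene.

Step 6
Reactants: 9 5,7-dimethoxy-8-[(1E)-3-methylbuta-1,3-dien-1-yl]-2H-chromen-2-one (two molecules)
Product: 11 8-[(1R,6R)-6-[(E)-2-(5,7-dimethoxy-2-oxo-2H-chromen-8-yl)ethenyl]-3,6-dimethylcyclohex-2-en-1-yl]-5,7-dimethoxy-2H-chromen-2-one (CNP0164660.2), via bis(styryl)cyclobutane photodimer 10 (not isolated)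
Conditions: (a) [Ir(ppy)2(dtbbpy)]PF6 (1 mol %), 450 nm LEDs, degassed THF (0.3 M), −30 °C; (b) in the dark, premixed Ni(cod)2 (10 mol %) and bulky C2-symmetric chiral NHC L* (free carbene, SIPE/ANIPE class, 11 mol %), THF, −30 → 0 °C
Reagents that add atoms: none
Why: Proposed new method: stage (a) is a known-type triplet-sensitised head-to-head [2+2] dimerisation of a 1-aryl-1,3-diene (CH2–CH2 bond first, then closure of the bis-allylic biradical to the 1,2-dialkenylcyclobutane 10; the low-energy sensitiser, ET about 49 kcal/mol, is chosen to excite the aryl-diene but not the coumarin C3=C4, and 10 is kept cold because its doubly allylic quaternary–quaternary bond is expected to be thermally labile); stage (b) is the new step, an enantioconvergent Ni(0)/chiral-NHC ring expansion in which Ni(0) bound to a styryl C=C inserts into that strained C–C bond to give a catalyst-bound (NHC)Ni(η3-allyl)(η1-allyl) species that has lost both ring stereocentres of 10 (so rac-trans, cis and E/Z isomers converge through η3–η1–η3 shifts), and C–C reductive elimination between the benzylic terminus of one allyl and the methyl-bearing terminus of the other inside the chiral pocket closes the cyclohexene and sets C1 and C6 together (aryl cis to styryl and (1R,6R) with the ligand antipode selected by screening, exocyclic alkene E from the syn-allyl); this is a stepwise organometallic 1,3-carbon shift whose closest known relatives are the Ni(0)-catalysed isomerisation of cis-1,2-divinylcyclobutane to 4-vinylcyclohexene/cycloocta-1,5-diene and the Ni(0)–NHC vinylcyclopropane-to-cyclopentene rearrangement, neither of which has been made enantioselective or used to form a quaternary stereocentre.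

## Compound list

1 | resorcinol (benzene-1,3-diol) | Oc1cccc(O)c1 | starting material
2 | 1,3-dimethoxybenzene | COc1cccc(OC)c1 | intermediate
3 | 2-(3,5-dimethoxyphenyl)-4,4,5,5-tetramethyl-1,3,2-dioxaborolane | COc1cc(OC)cc(c1)B1OC(C)(C)C(C)(C)O1 | intermediate (not isolated)
4 | 3,5-dimethoxyphenol | COc1cc(O)cc(OC)c1 | intermediate
5 | ethyl propiolate (ethyl prop-2-ynoate) | CCOC(=O)C#C | starting material
6 | 5,7-dimethoxy-2H-chromen-2-one | COc1cc(OC)c2ccc(=O)oc2c1 | intermediate
7 | 8-iodo-5,7-dimethoxy-2H-chromen-2-one | COc1cc(OC)c2ccc(=O)oc2c1I | intermediate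
8 | isoprene (2-methylbuta-1,3-diene) | CC(=C)C=C | starting material
9 | 5,7-dimethoxy-8-[(1E)-3-methylbuta-1,3-dien-1-yl]-2H-chromen-2-one | COc1cc(OC)c2ccc(=O)oc2c1/C=C/C(C)=C | intermediate
10 | rac-trans-1,2-dimethyl-1,2-bis[(E)-2-(5,7-dimethoxy-2-oxo-2H-chromen-8-yl)ethenyl]cyclobutane (racemic, (1S,2S) drawn; the cis/trans ratio does not matter because step 6 erases both ring stereocentres) | C[C@@]1(/C=C/c2c(OC)cc(OC)c3ccc(=O)oc23)CC[C@@]1(C)/C=C/c1c(OC)cc(OC)c2ccc(=O)oc12 | intermediate (not isolated)
11 | 8-[(1R,6R)-6-[(E)-2-(5,7-dimethoxy-2-oxo-2H-chromen-8-yl)ethenyl]-3,6-dimethylcyclohex-2-en-1-yl]-5,7-dimethoxy-2H-chromen-2-one | COc1cc(OC)c2ccc(=O)oc2c1/C=C/[C@@]1(C)CCC(C)=C[C@H]1c1c(OC)cc(OC)c2ccc(=O)oc12 | target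

## Step count and risks

Total steps: 6. Longest linear sequence: 6 (1 → 11).

The three steps most likely to fail:

**Step 6 (the proposed new step).** Stage (a) may be spoiled by photocycloaddition at the coumarin C3=C4 or by E/Z scrambling. In stage (b) the Ni(0) catalyst may be sequestered by the coumarin alkenes, may couple the two benzylic termini to give a cyclooctadiene, or may give low dr or ee. The fallback uses known chemistry only and sets out from 7 and isoprene 8. Benzophenone-sensitised photodimerisation of neat isoprene, followed by fractional distillation, gives rac-trans-1,2-dimethyl-1,2-divinylcyclobutane F1. A twofold Jeffery–Heck reaction of F1 with 7 (2.1 equiv; Pd(OAc)2, Bu4NCl, NaHCO3, DMF, 40 °C) gives 10; the alkyl-Pd intermediate has a β-hydrogen only on the benzylic side, so only the E-styryl arms can form. Warming crude 10 in toluene at 60–80 °C brings about the known thermal vinylcyclobutane-to-cyclohexene 1,3-shift through the bis-allylic diradical. After chromatography this gives the racemate, that is 11 together with its (1S,6S)-enantiomer F2. Preparative chiral SFC removes F2, and the route is rejoined at 11.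

**Step 5.** The aryl group may add at the isopropenyl terminus of isoprene (2-methyl regioisomer), and the diene may polymerise or dimerise at 60 °C. The fallback sets out from 7. A Heck reaction with 2-methylbut-3-en-2-ol under the same Pd conditions at 80 °C, on a monosubstituted alkene with no regiochemical ambiguity, gives the tertiary allylic alcohol 8-[(1E)-3-hydroxy-3-methylbut-1-en-1-yl]-5,7-dimethoxy-2H-chromen-2-one F3. Acid-catalysed dehydration of F3 (PPTS, 4 Å MS, toluene, 70 °C) through the stabilised allylic cation gives the diene, and the route is rejoined at 9.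

**Step 4.** Iodination may also occur at C6 (or C3) and give isomers that are hard to separate. The fallback fixes the regiochemistry before the lactone is built and sets out from 4. Carbamoylation (Et2NCOCl, K2CO3, MeCN, reflux) gives 3,5-dimethoxyphenyl N,N-diethylcarbamate F4. Directed ortho-metalation (s-BuLi, TMEDA, THF, −78 °C) at the position flanked by the carbamate and a methoxy group, then an I2 quench, gives 2-iodo-3,5-dimethoxyphenyl N,N-diethylcarbamate F5. Hydrolysis (NaOH, EtOH/H2O, reflux) gives 2-iodo-3,5-dimethoxyphenol F6. A Pd-free Pechmann-type annulation of F6 with ethyl propiolate 5 (ZnCl2, dioxane, 90 °C) at the only free ortho position gives the iodocoumarin, and the route is rejoined at 7.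

## Further compounds

F1 | step 6 | rac-trans-1,2-dimethyl-1,2-divinylcyclobutane (one enantiomer drawn) | C[C@@]1(C=C)CC[C@@]1(C)C=C
F2 | step 6 | 8-[(1S,6S)-6-[(E)-2-(5,7-dimethoxy-2-oxo-2H-chromen-8-yl)ethenyl]-3,6-dimethylcyclohex-2-en-1-yl]-5,7-dimethoxy-2H-chromen-2-one (enantiomer of 11) | COc1cc(OC)c2ccc(=O)oc2c1/C=C/[C@]1(C)CCC(C)=C[C@@H]1c1c(OC)cc(OC)c2ccc(=O)oc12
F3 | step 5 | 8-[(1E)-3-hydroxy-3-methylbut-1-en-1-yl]-5,7-dimethoxy-2H-chromen-2-one | COc1cc(OC)c2ccc(=O)oc2c1/C=C/C(C)(C)O
F4 | step 4 | 3,5-dimethoxyphenyl N,N-diethylcarbamate | CCN(CC)C(=O)Oc1cc(OC)cc(OC)c1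
F5 | step 4 | 2-iodo-3,5-dimethoxyphenyl N,N-diethylcarbamate | CCN(CC)C(=O)Oc1cc(OC)cc(OC)c1I
F6 | step 4 | 2-iodo-3,5-dimethoxyphenol | COc1cc(O)c(I)c(OC)c1
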